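**Plan**

- Cuts (retrosynthesis): the 2β,3β-epoxide oxygen (from the 1β-allylic alcohol); ring A at C1=C2 (metathesis) and C3–C4 (aldol); the lactone at C4–C5 (tethered Michael addition) and C10–C1 (vinyl addition); C6–C7 (carbonylation); ring D at C13–C16 (ketyl–alkyne); ring C at C9–C11 (aldol of a triketone).
- Enabling feature: C8, the all-carbon quaternary centre shared by rings B, C and D. Its four branches (C6 and C9 of ring B, C14 of ring C, C15 of the ring D bridge) are those of a 2,2-disubstituted cyclopentane-1,3-dione whose two carbonyls (C6, C9) are enantiotopic.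
- Forward order: ring B (the dione) → ring C (step 3) → oxygen moved from C12 to C13 and ring D closed (steps 5–10) → C7 ester and 19,10-lactone (steps 13–18) → ring A (steps 19–21) → 1β-OH and epoxide (steps 22–24) → deprotection.
- Stereochemistry: C8 from L-proline; C9 and C13 relayed from C8; C10 by addition anti to C11; C5 through the 10α-oxygen tether; C6 by equilibration; C4 by convex-face aldol; C1 by β-face peroxide addition; C2/C3 by 1β-OH-directed epoxidation.

Key step: step 3

Assumption (numbering and open centres): gibberellane numbering is used throughout (indane C7a = C8, C3a = C9, C1 = C6, C2 = C5, C3 = C10, C4 = C11, C5 = C12, C6 = C13, C7 = C14; propargyl = C15–C17), and β is the face of ring B that carries C15. Centres that are later oxidised or enolised (C13 in 10–15, C10 in 12–23, C4 in 27, C3 in 28 and 29) are carried as epimer mixtures and written without configuration. L-Proline is assumed to induce the same spatial sense at C8 as in the parent methyl series.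

**Route**

Step 1
Reactants: 1 cyclopentane-1,3-dione; 2 propargyl bromide
Product: 3 2-(prop-2-yn-1-yl)cyclopentane-1,3-dione
Conditions: aq. NaOH (1.0 equiv), H2O, 0 → 60 °C
Reagents that add atoms: none
Why: The sodium enolate of the acidic cyclic 1,3-dione is C-alkylated in water by the reactive propargylic bromide (enolate alkylation); no stereocentre is formed.

Step 2
Reactants: 3 2-(prop-2-yn-1-yl)cyclopentane-1,3-dione; 4 methyl vinyl ketone
Product: 5 2-(3-oxobutyl)-2-(prop-2-yn-1-yl)cyclopentane-1,3-dione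
Conditions: AcOH (cat.), H2O, 70 °C
Reagents that add atoms: none
Why: Michael addition of the 2-substituted 1,3-dione to the enone builds the achiral quaternary carbon (future C8) that carries C15 and the C14–C11 chain.

Step 3
Reactants: 5 2-(3-oxobutyl)-2-(prop-2-yn-1-yl)cyclopentane-1,3-dione
Product: 8 (7aR)-7a-(prop-2-yn-1-yl)-2,3,7,7a-tetrahydro-1H-indene-1,5(6H)-dione, via cis-fused aldol ketol 7 (not isolated)
Conditions: L-proline 6 (0.3 equiv), DMF, rt; then conc. H2SO4 (0.5 equiv), DMF, 95 °C
Reagents that add atoms: none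
Why: L-Proline condenses with the unhindered side-chain methyl ketone to give the C11=C12 enamine, whose carboxylic acid hydrogen-bonds to and so selects one of the two enantiotopic ring carbonyls (C9) for C11–C9 bond formation; hydrolysis of the iminium releases ketol 7 and the catalyst, and acid then dehydrates 7 to the conjugated enone. The closest known reaction is the proline-catalysed intramolecular aldol desymmetrisation of 2-methyl-2-(3-oxobutyl)cyclopentane-1,3-dione (Hajos–Parrish reaction). Ring C closes in a 6-(enolendo)-exo-trig aldol mode. The one stereocentre that survives, C8, is set by the catalyst: L-proline should give the same spatial arrangement as in the methyl series, which here has the descriptor R because propargyl outranks C14, and which is the C8 configuration of the target. The step needs enantiotopic-group selection and chemoselective enamine formation; the symmetric dione keeps the two carbonyls equivalent until the catalyst binds, the ring ketones are too hindered to form enamines competitively, and the slim propargyl group is an inert spectator.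

Step 4
Reactants: 8 (7aR)-7a-(prop-2-yn-1-yl)-2,3,7,7a-tetrahydro-1H-indene-1,5(6H)-dione
Product: 9 C6 ethylene ketal of 8
Conditions: (Me3SiOCH2)2 (1.5 equiv), TMSOTf (5 mol%), CH2Cl2, −78 → −20 °C
Reagents that add atoms: 1,2-bis(trimethylsilyloxy)ethane, C[Si](C)(C)OCCO[Si](C)(C)C
Why: Silyl-triflate-catalysed ketalisation at low temperature should select the saturated C6 cyclopentanone over the less electrophilic conjugated C12 ketone and leave the C9=C11 bond in place (chemoselective ketalisation).

Step 5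
Reactants: 9 C6 ethylene ketal of 8
Product: 10 13-hydroxy enone ketal (C13 epimers)
Conditions: LiN(i-Pr)2 (1.1 equiv), THF, −78 °C (9 added to the base); 2-(phenylsulfonyl)-3-phenyloxaziridine (1.3 equiv), −78 °C; aq. NH4Cl
Reagents that add atoms: 2-(phenylsulfonyl)-3-phenyloxaziridine, O=S(=O)(N1OC1c1ccccc1)c1ccccc1
Why: Kinetic deprotonation of the enone gives the cross-conjugated C12–C13 enolate, which the N-sulfonyloxaziridine hydroxylates at C13 (enolate hydroxylation); the carbinol is later oxidised, so its configuration does not matter.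

Step 6
Reactants: 10 13-hydroxy enone ketal
Product: 13 10,13-dihydroxy-9(11)-en-12-one ketal (C10 and C13 epimers), via bis-TMS dienol ether 11 (not isolated), via 13-O-TMS 10-hydroxy enone 12 (not isolated)
Conditions: TMSOTf (2.5 equiv), Et3N (3.5 equiv), CH2Cl2, 0 °C; pentane filtration; mCPBA (1.1 equiv), NaHCO3, CH2Cl2, −20 °C; citric acid, MeOH, 0 °C
Reagents that add atoms: mCPBA, OOC(=O)c1cccc(Cl)c1; TMSOTf, C[Si](C)(C)OS(=O)(=O)C(F)(F)F (silyl groups of 11 and 12 only, lost on work-up)
Why: Equilibrating amine/silyl triflate enolisation gives the extended C12(O)=C11–C9=C10 dienol ether and the peracid attacks its terminal C9=C10 bond, placing oxygen at C10 (vinylogous Rubottom oxidation); the terminal alkyne and the ketal are inert to the peracid.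

Step 7
Reactants: 13 10,13-dihydroxy-9(11)-en-12-one ketal
Product: 15 9β-H 11-ene-10,13-diol ketal, via 12-tosylhydrazone 14 (not isolated)
Conditions: TsNHNH2 (1.2 equiv), EtOH, 40 °C; evaporation; catecholborane (4 equiv), CHCl3, 0 °C; NaOAc·3H2O, 60 °C
Reagents that add atoms: p-toluenesulfonyl hydrazide, Cc1ccc(cc1)S(=O)(=O)NN (atoms in 14 only, none remain in 15)
Why: Hydride reduction of the conjugated tosylhydrazone and loss of sulfinate give an allylic diazene that expels dinitrogen by a suprafacial 1,5-hydrogen shift (reductive transposition of an enone tosylhydrazone), which removes the C12 oxygen, moves the alkene to C11=C12 beside the C13 carbinol and should deliver H9 on the propargyl face, because hydride adds to C12=N anti to the angular C8 substituent as in related ring-fused enones.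

Step 8
Reactants: 15 9β-H 11-ene-10,13-diol ketal
Product: 16 10-hydroxy-11-en-13-one ketal
Conditions: MnO2 (20 equiv), CH2Cl2, rt
Reagents that add atoms: none
Why: MnO2 oxidises only the allylic C13 alcohol and leaves the saturated C10 alcohol, which completes the move of the ring C carbonyl from C12 to C13 (allylic oxidation).

Step 9
Reactants: 16 10-hydroxy-11-en-13-one ketal
Product: 17 10-hydroxy-13-one ketal
Conditions: LiBH(s-Bu)3 (2.2 equiv), THF, −78 °C; aq. NH4Cl
Reagents that add atoms: none
Why: The hindered trialkylborohydride adds hydride in 1,4-fashion to the cyclohexenone whose β-carbon (C11) carries no extra substituent, and the resulting boron enolate resists further reduction (conjugate reduction); alkyne and ketal are untouched.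

Step 10
Reactants: 17 10-hydroxy-13-one ketal
Product: 18 tricyclic diol (rings B/C/D; 13-OH bridgehead, 16-methylene, 10-OH, C6 ketal)
Conditions: SmI2 (3 equiv), HMPA, t-BuOH (2 equiv), THF, 0 °C → rt
Reagents that add atoms: none
Why: Single-electron reduction gives the C13 ketyl, which adds 5-exo-dig to the alkyne held on C8 (ketyl–alkyne reductive cyclisation) and closes ring D with the tertiary 13-OH and the exocyclic C16=C17; the C13 configuration is dictated by the two-carbon bridge anchored at C8.

Step 11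
Reactants: 18 tricyclic diol
Product: 19 10,13-bis-O-TBS ether of 18
Conditions: TBSOTf (3 equiv), 2,6-lutidine (5 equiv), CH2Cl2, 0 °C → rt
Reagents that add atoms: tert-butyldimethylsilyl triflate, CC(C)(C)[Si](C)(C)OS(=O)(=O)C(F)(F)F
Why: The silyl triflate silylates both the secondary C10 and the tertiary allylic C13 hydroxyl (silyl ether formation), and the buffered medium spares the ketal.

Step 12
Reactants: 19 10,13-bis-O-TBS ether
Product: 20 6-ketone (10,13-bis-OTBS)
Conditions: PPTS (0.3 equiv), acetone/H2O (10:1), 55 °C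
Reagents that add atoms: water, O
Why: Mild acid-catalysed ketal hydrolysis frees the C6 ketone while both silyl ethers and the allylic 13-silyloxy-16-ene unit survive.

Step 13
Reactants: 20 6-ketone
Product: 21 C5=C6 enol triflate
Conditions: KN(SiMe3)2 (1.3 equiv), THF, −78 °C; PhNTf2 (1.4 equiv), −78 → 0 °C
Reagents that add atoms: N-phenylbis(trifluoromethanesulfonimide), O=S(=O)(N(c1ccccc1)S(=O)(=O)C(F)(F)F)C(F)(F)F
Why: The C6 ketone can enolise only toward C5 because C8 is quaternary, and O-sulfonylation of the potassium enolate gives the enol triflate (the β-silyloxy group is a poor leaving group at low temperature).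

Step 14
Reactants: 21 C5=C6 enol triflate
Product: 22 2-(trimethylsilyl)ethyl 5-ene-7-oate (10-OTBS, 13-OTBS)
Conditions: Pd(OAc)2 (10 mol%), dppf (12 mol%), CO (1 atm), Me3SiCH2CH2OH (10 equiv), Et3N (3 equiv), DMF, 60 °C
Reagents that add atoms: carbon monoxide, [C-]#[O+]; 2-(trimethylsilyl)ethanol, C[Si](C)(C)CCO
Why: Oxidative addition of zerovalent palladium into the enol triflate, CO insertion and alcoholysis install C7 on C6 (alkoxycarbonylation) and make C5 the β-carbon of an enoate; the alkyne is no longer present at this stage.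

Step 15
Reactants: 22 2-(trimethylsilyl)ethyl 5-ene-7-oate
Product: 23 10-hydroxy enoate (13-OTBS)
Conditions: HF·pyridine, pyridine, THF, 0 °C → rt
Reagents that add atoms: none
Why: Buffered HF should cleave the secondary allylic silyl ether much faster than the tertiary 13-O-silyl ether and does not trigger the fluoride elimination of the silylethyl ester (selective desilylation).

Step 16
Reactants: 23 10-hydroxy enoate
Product: 24 10-oxo enoate (9β-H)
Conditions: Dess–Martin periodinane (1.5 equiv), NaHCO3, CH2Cl2, rt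
Reagents that add atoms: none
Why: Periodinane oxidation gives the C10 ketone; C9 is now α to this ketone, so any 9-epimer carried from step 7 can equilibrate (trace DBU) to the cis B/C fusion with H9 syn to C15.

Step 17
Reactants: 24 10-oxo enoate
Product: 26 10α-propionyloxy-10β-vinyl enoate, via 10-vinyl carbinol alkoxide 25 (not isolated)
Conditions: CH2=CHMgBr (2 equiv), CeCl3 (2 equiv), THF, −78 °C; then (EtCO)2O (4 equiv), −78 → 0 °C
Reagents that add atoms: vinylmagnesium bromide, C=C[Mg]Br; propionic anhydride, CCC(=O)OC(=O)CC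
Why: The weakly basic cerium reagent CH2=CHCeCl2 adds 1,2 to the cyclopentenone from the β face (syn to H9, anti to C11), which puts C1 β and the oxygen α at C10, and the alkoxide is acylated in the flask (carbonyl addition, O-acylation).

Step 18
Reactants: 26 10α-propionyloxy-10β-vinyl enoate
Product: 27 19,10-lactone (10β-vinyl, 5β-H, 6β-ester; C4 epimers)
Conditions: KN(SiMe3)2 (1.1 equiv), THF, −78 → −40 °C; t-BuOH (3 equiv), −40 → 0 °C; aq. NH4Cl
Reagents that add atoms: none
Why: The propionate enolate, tethered through the 10α oxygen, adds 5-exo-trig to C5 of the enoate (intramolecular Michael addition), so the new C4–C5 bond is necessarily cis to the C10–O bond, and alkoxide equilibration of the C6 ester enolate should place C7 trans to the C4–C5 bond (H5/H6 trans).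

Step 19
Reactants: 27 19,10-lactone
Product: 28 4-(1-hydroxyallyl) lactone (natural C4 configuration, C18 β; C3 epimers)
Conditions: LiN(i-Pr)2 (1.2 equiv), THF, −78 °C; acrolein (3 equiv), −78 °C; AcOH quench
Reagents that add atoms: acrolein, C=CC=O
Why: The lactone α-proton is more acidic and more exposed than the hindered C6 ester proton, and the lactone enolate should add 1,2 to acrolein on the convex face of the cis-fused lactone/ring B bicycle (aldol addition), which sets C4 with the new C3 chain syn to the C10 vinyl group and the methyl toward ring B.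

Step 20
Reactants: 28 4-(1-hydroxyallyl) lactone
Product: 29 1-en-3-ol (ring A closed; C3 epimers)
Conditions: second-generation Hoveyda–Grubbs catalyst (10 mol%), 2,6-dichloro-1,4-benzoquinone (10 mol%), toluene (0.005 M), 80 °C
Reagents that add atoms: none
Why: Ring-closing metathesis of the two monosubstituted vinyl groups held cis-1,3 on the lactone ring forms C1=C2 with loss of ethylene; the hindered 1,1-disubstituted C16=C17 bond beside the silyl ether should not be engaged.

Step 21
Reactants: 29 1-en-3-ol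
Product: 30 1-en-3-one
Conditions: MnO2 (20 equiv), CH2Cl2, rt
Reagents that add atoms: none
Why: Allylic oxidation converges both C3 epimers to one enone and activates C1 for conjugate attack.

Step 22
Reactants: 30 1-en-3-one
Product: 31 1β,2β-epoxy-3-one
Conditions: t-BuOOH (3 equiv), DBU (1.5 equiv), CH2Cl2, 0 °C → rt
Reagents that add atoms: tert-butyl hydroperoxide, CC(C)(C)OO
Why: tert-Butyl peroxide anion adds to C1 on the β face, anti to the axial C10–O bond and away from the lactone bridge and C11, and the enolate closes the epoxide (nucleophilic epoxidation); the electron-rich C16=C17 bond does not react with a nucleophilic oxidant.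

Step 23
Reactants: 31 1β,2β-epoxy-3-one
Product: 33 1β-hydroxy-2-ene (13-OTBS, silylethyl ester), via epoxy hydrazone 32 (not isolated)
Conditions: N2H4·H2O (3 equiv), AcOH (0.3 equiv), MeOH, 0 °C → rt
Reagents that add atoms: hydrazine, NN (atoms in 32 only, none remain in 33)
Why: In the Wharton transposition the C3 hydrazone opens the epoxide, loses dinitrogen and leaves C2=C3, and the C1–O bond is never broken, so the β configuration at C1 set in step 22 is retained.

Step 24
Reactants: 33 1β-hydroxy-2-ene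
Product: 34 13-O-TBS 2-(trimethylsilyl)ethyl ester of the target gibberellin
Conditions: VO(acac)2 (5 mol%), t-BuOOH (1.5 equiv), CH2Cl2, 0 °C → rt
Reagents that add atoms: tert-butyl hydroperoxide, CC(C)(C)OO
Why: The axial 1β-hydroxyl binds the vanadium peroxide and delivers oxygen to the same face of C2=C3 (hydroxyl-directed epoxidation), while C16=C17 has no free allylic hydroxyl (13-O is silylated) and should stay intact.

Step 25
Reactants: 34 13-O-TBS 2-(trimethylsilyl)ethyl ester of the target gibberellin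
Product: 35 target gibberellin (2β,3β-epoxy-1β,13-dihydroxy-20-norgibberell-16-ene-7,19-dioic acid 19,10-lactone)
Conditions: Bu4NF (6 equiv), THF, rt → 45 °C; aq. NaH2PO4 (pH 4)
Reagents that add atoms: none
Why: Fluoride cleaves the silylethyl ester by β-elimination and removes the tertiary silyl ether; the cis epoxy alcohol cannot undergo Payne rearrangement and the lactone is stable to these conditions.

**Compound list**

1 | cyclopentane-1,3-dione | O=C1CCC(=O)C1 | starting material
2 | propargyl bromide | C#CCBr | starting material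
3 | 2-(prop-2-yn-1-yl)cyclopentane-1,3-dione | C#CCC1C(=O)CCC1=O | intermediate
4 | methyl vinyl ketone | CC(=O)C=C | starting material
5 | 2-(3-oxobutyl)-2-(prop-2-yn-1-yl)cyclopentane-1,3-dione | C#CCC1(CCC(C)=O)C(=O)CCC1=O | intermediate
6 | L-proline | OC(=O)[C@@H]1CCCN1 | starting material
7 | (3aS,7aR)-3a-hydroxy-7a-(prop-2-yn-1-yl)hexahydro-1H-indene-1,5(6H)-dione (cis-fused, OH syn to propargyl) | C#CC[C@]12CCC(=O)C[C@@]1(O)CCC2=O | intermediate
8 | (7aR)-7a-(prop-2-yn-1-yl)-2,3,7,7a-tetrahydro-1H-indene-1,5(6H)-dione | C#CC[C@]12CCC(=O)C=C1CCC2=O | intermediate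
9 | C6 ethylene ketal of 8, (7a′R)-7a′-(prop-2-yn-1-yl)-2′,3′,7′,7a′-tetrahydrospiro[1,3-dioxolane-2,1′-inden]-5′(6′H)-one | C#CC[C@]12CCC(=O)C=C1CCC23OCCO3 | intermediate
10 | 13-hydroxy enone ketal (C13 epimers) | C#CC[C@]12CC(O)C(=O)C=C1CCC23OCCO3 | intermediate
11 | 12,13-bis(trimethylsilyloxy)-9,11-diene ketal | C#CC[C@]12CC(O[Si](C)(C)C)C(O[Si](C)(C)C)=CC1=CCC23OCCO3 | intermediate
12 | 10-hydroxy-13-(trimethylsilyloxy)-9(11)-en-12-one ketal | C#CC[C@]12CC(O[Si](C)(C)C)C(=O)C=C1C(O)CC23OCCO3 | intermediate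
13 | 10,13-dihydroxy-9(11)-en-12-one ketal (C10, C13 epimers) | C#CC[C@]12CC(O)C(=O)C=C1C(O)CC23OCCO3 | intermediate
14 | 12-tosylhydrazone of 13 | C#CC[C@]12CC(O)C(=NNS(=O)(=O)c3ccc(C)cc3)C=C1C(O)CC24OCCO4 | intermediate
15 | 9β-H 11-ene-10,13-diol ketal (H9 syn to propargyl) | C#CC[C@]12CC(O)C=C[C@H]1C(O)CC23OCCO3 | intermediate
16 | 9β-H 10-hydroxy-11-en-13-one ketal | C#CC[C@]12CC(=O)C=C[C@H]1C(O)CC23OCCO3 | intermediate
17 | 9β-H 10-hydroxy-13-one ketal | C#CC[C@]12CC(=O)CC[C@H]1C(O)CC23OCCO3 | intermediate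
18 | tricyclic diol: rings B/C/D, C6 ethylene ketal, 10-OH, bridgehead 13-OH, 16-methylene, 9β-H | C=C1C[C@]23C[C@@]1(O)CC[C@H]2C(O)CC34OCCO4 | intermediate
19 | 10,13-bis-O-TBS ether of 18 | C=C1C[C@]23C[C@@]1(O[Si](C)(C)C(C)(C)C)CC[C@H]2C(O[Si](C)(C)C(C)(C)C)CC34OCCO4 | intermediate
20 | 6-ketone (10,13-bis-OTBS) | C=C1C[C@]23C[C@@]1(O[Si](C)(C)C(C)(C)C)CC[C@H]2C(O[Si](C)(C)C(C)(C)C)CC3=O | intermediate
21 | C5=C6 enol triflate | C=C1C[C@]23C[C@@]1(O[Si](C)(C)C(C)(C)C)CC[C@H]2C(O[Si](C)(C)C(C)(C)C)C=C3OS(=O)(=O)C(F)(F)F | intermediate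
22 | 2-(trimethylsilyl)ethyl 5-ene-7-oate (10,13-bis-OTBS) | C=C1C[C@]23C[C@@]1(O[Si](C)(C)C(C)(C)C)CC[C@H]2C(O[Si](C)(C)C(C)(C)C)C=C3C(=O)OCC[Si](C)(C)C | intermediate
23 | 10-hydroxy enoate (13-OTBS) | C=C1C[C@]23C[C@@]1(O[Si](C)(C)C(C)(C)C)CC[C@H]2C(O)C=C3C(=O)OCC[Si](C)(C)C | intermediate
24 | 10-oxo enoate (9β-H) | C=C1C[C@]23C[C@@]1(O[Si](C)(C)C(C)(C)C)CC[C@H]2C(=O)C=C3C(=O)OCC[Si](C)(C)C | intermediate
25 | 10α-hydroxy-10β-vinyl enoate (formed as its alkoxide) | C=C1C[C@]23C[C@@]1(O[Si](C)(C)C(C)(C)C)CC[C@H]2[C@](O)(C=C)C=C3C(=O)OCC[Si](C)(C)C | intermediate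
26 | 10α-propionyloxy-10β-vinyl enoate | C=C1C[C@]23C[C@@]1(O[Si](C)(C)C(C)(C)C)CC[C@H]2[C@](OC(=O)CC)(C=C)C=C3C(=O)OCC[Si](C)(C)C | intermediate
27 | 19,10-lactone: 10β-vinyl, 5β-H, 6β-CO2CH2CH2SiMe3, 13-OTBS (C4 epimers) | C=C1C[C@]23C[C@@]1(O[Si](C)(C)C(C)(C)C)CC[C@H]2[C@@]1(C=C)OC(=O)C(C)[C@H]1[C@@H]3C(=O)OCC[Si](C)(C)C | intermediate
28 | 4-(1-hydroxyallyl)-4-methyl lactone, natural C4 configuration (C3 epimers) | C=C1C[C@]23C[C@@]1(O[Si](C)(C)C(C)(C)C)CC[C@H]2[C@@]1(C=C)OC(=O)[C@@](C)([C@H]1[C@@H]3C(=O)OCC[Si](C)(C)C)C(O)C=C | intermediate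
29 | 3-hydroxy-1-ene, rings A–D and lactone complete (C3 epimers) | C=C1C[C@]23C[C@@]1(O[Si](C)(C)C(C)(C)C)CC[C@H]2[C@@]12OC(=O)[C@@](C)([C@H]1[C@@H]3C(=O)OCC[Si](C)(C)C)C(O)C=C2 | intermediate
30 | 1-en-3-one | C=C1C[C@]23C[C@@]1(O[Si](C)(C)C(C)(C)C)CC[C@H]2[C@@]12OC(=O)[C@@](C)([C@H]1[C@@H]3C(=O)OCC[Si](C)(C)C)C(=O)C=C2 | intermediate
31 | 1β,2β-epoxy-3-one | C=C1C[C@]23C[C@@]1(O[Si](C)(C)C(C)(C)C)CC[C@H]2[C@@]12OC(=O)[C@@](C)([C@H]1[C@@H]3C(=O)OCC[Si](C)(C)C)C(=O)[C@H]1O[C@H]12 | intermediate
32 | 3-hydrazone of 31 | C=C1C[C@]23C[C@@]1(O[Si](C)(C)C(C)(C)C)CC[C@H]2[C@@]12OC(=O)[C@@](C)([C@H]1[C@@H]3C(=O)OCC[Si](C)(C)C)C(=NN)[C@H]1O[C@H]12 | intermediate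
33 | 1β-hydroxy-2-ene (13-OTBS, 7-silylethyl ester) | C=C1C[C@]23C[C@@]1(O[Si](C)(C)C(C)(C)C)CC[C@H]2[C@@]12OC(=O)[C@@](C)([C@H]1[C@@H]3C(=O)OCC[Si](C)(C)C)C=C[C@H]2O | intermediate
34 | 13-O-TBS 2-(trimethylsilyl)ethyl ester of the target gibberellin | C=C1C[C@]23C[C@@]1(O[Si](C)(C)C(C)(C)C)CC[C@H]2[C@@]12OC(=O)[C@@](C)([C@H]1[C@@H]3C(=O)OCC[Si](C)(C)C)[C@H]1O[C@H]1[C@H]2O | intermediate
35 | target gibberellin: 2β,3β-epoxy-1β,13-dihydroxy-20-norgibberell-16-ene-7,19-dioic acid 19,10-lactone | C=C1C[C@]23C[C@@]1(O)CC[C@H]2[C@@]12OC(=O)[C@@](C)([C@H]1[C@@H]3C(=O)O)[C@H]1O[C@H]1[C@H]2O | target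

**Count and risks**

Total step count: 25. Longest linear sequence: 25 steps (fully linear from 1).

Most likely to fail, with fallbacks:

Step 18 (tethered Michael lactonisation). The tertiary propionate enolate may undergo ester-enolate Claisen rearrangement across the 10-vinyl or ring alkene, transfer its acyl group, or add too slowly to the hindered enoate. The fallback sets out from 25 (isolated by NH4Cl quench of step 17 before acylation) and returns at 27 by a Ueno–Stork radical cyclisation. Ethyl prop-1-enyl ether and NBS give the bromoacetal F1. Bu3SnH and AIBN generate a nucleophilic secondary radical that adds 5-exo-trig to C5 of the electron-poor enoate in preference to the unactivated 10-vinyl group, again cis to the 10α oxygen, to give the cyclic acetal F2. Aqueous AcOH gives the lactol F3; Dess–Martin oxidation and equilibration at C6 with KOt-Bu in t-BuOH then give 27.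

Step 20 (ring-closing metathesis). Both vinyl groups sit beside fully substituted carbons and the product is a bridged bicyclo[3.2.1]octene. The catalyst may fail to engage the 10-vinyl group or may isomerise the allylic alcohol, and the closure also fails if the aldol of step 19 occurred on the wrong lactone face. The fallback sets out from 24, closes ring A by carbonyl condensation and returns at 30. 2-Lithio-1,3-dithiane (from 1,3-dithiane and n-BuLi) with CeCl3, then propionic anhydride, gives the dithianyl propionate F4. KN(SiMe3)2 under the conditions of step 18 gives the dithianyl lactone F5. LiN(i-Pr)2 and acetaldehyde give the convex-face aldol adduct F6, and Swern oxidation gives the methyl ketone F7. PhI(OCOCF3)2 in aqueous MeCN unmasks the keto aldehyde F8. LiN(SiMe3)2 at −78 °C closes ring A to the hydroxy ketone F9, and mesylation followed by DBU elimination gives 30.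

Step 23 (Wharton transposition). Hydrazone formation at the C3 ketone, flanked by the quaternary C4 and the epoxide, may be slow, which leaves time for hydrazinolysis or retro-Claisen cleavage of the β-keto lactone. The fallback sets out from 31 and returns at 33 by a radical fragmentation. NaBH4 reduces the ketone to the epoxy alcohol F10. PhOC(S)Cl and pyridine give the phenyl thionocarbonate F11. Bu3SnH and AIBN in benzene at 80 °C generate the C3 radical, which opens the C2–O bond of the epoxide to the C1 alkoxyl radical; hydrogen transfer gives 33 with the C1–O bond untouched.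

**Further compounds**

F1 | step 18 | bromoacetal of 25 with 2-bromopropanal ethyl acetal unit | C=C1C[C@]23C[C@@]1(O[Si](C)(C)C(C)(C)C)CC[C@H]2[C@](OC(OCC)C(C)Br)(C=C)C=C3C(=O)OCC[Si](C)(C)C
F2 | step 18 | cyclic ethyl acetal (19-ethoxy-19,10-oxide; C4, C6, C19 epimers) | C=C1C[C@]23C[C@@]1(O[Si](C)(C)C(C)(C)C)CC[C@H]2[C@@]1(C=C)OC(OCC)C(C)[C@H]1C3C(=O)OCC[Si](C)(C)C
F3 | step 18 | lactol (19-hydroxy-19,10-oxide) | C=C1C[C@]23C[C@@]1(O[Si](C)(C)C(C)(C)C)CC[C@H]2[C@@]1(C=C)OC(O)C(C)[C@H]1C3C(=O)OCC[Si](C)(C)C
F4 | step 20 | 10α-propionyloxy-10β-(1,3-dithian-2-yl) enoate | C=C1C[C@]23C[C@@]1(O[Si](C)(C)C(C)(C)C)CC[C@H]2[C@](OC(=O)CC)(C4SCCCS4)C=C3C(=O)OCC[Si](C)(C)C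
F5 | step 20 | 10β-dithianyl 19,10-lactone (C4 epimers) | C=C1C[C@]23C[C@@]1(O[Si](C)(C)C(C)(C)C)CC[C@H]2[C@@]1(C4SCCCS4)OC(=O)C(C)[C@H]1[C@@H]3C(=O)OCC[Si](C)(C)C
F6 | step 20 | 4-(1-hydroxyethyl) dithianyl lactone | C=C1C[C@]23C[C@@]1(O[Si](C)(C)C(C)(C)C)CC[C@H]2[C@@]1(C4SCCCS4)OC(=O)[C@@](C)([C@H]1[C@@H]3C(=O)OCC[Si](C)(C)C)C(C)O
F7 | step 20 | 4-acetyl dithianyl lactone | C=C1C[C@]23C[C@@]1(O[Si](C)(C)C(C)(C)C)CC[C@H]2[C@@]1(C4SCCCS4)OC(=O)[C@@](C)([C@H]1[C@@H]3C(=O)OCC[Si](C)(C)C)C(C)=O
F8 | step 20 | 4-acetyl-10-formyl lactone | C=C1C[C@]23C[C@@]1(O[Si](C)(C)C(C)(C)C)CC[C@H]2[C@@]1(C=O)OC(=O)[C@@](C)([C@H]1[C@@H]3C(=O)OCC[Si](C)(C)C)C(C)=O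
F9 | step 20 | 1-hydroxy-3-one (ring A closed; C1 epimers) | C=C1C[C@]23C[C@@]1(O[Si](C)(C)C(C)(C)C)CC[C@H]2[C@@]12OC(=O)[C@@](C)([C@H]1[C@@H]3C(=O)OCC[Si](C)(C)C)C(=O)CC2O
F10 | step 23 | 1β,2β-epoxy-3-ol (C3 epimers) | C=C1C[C@]23C[C@@]1(O[Si](C)(C)C(C)(C)C)CC[C@H]2[C@@]12OC(=O)[C@@](C)([C@H]1[C@@H]3C(=O)OCC[Si](C)(C)C)C(O)[C@H]1O[C@H]12
F11 | step 23 | 3-O-(phenoxythiocarbonyl) derivative of F10 | C=C1C[C@]23C[C@@]1(O[Si](C)(C)C(C)(C)C)CC[C@H]2[C@@]12OC(=O)[C@@](C)([C@H]1[C@@H]3C(=O)OCC[Si](C)(C)C)C(OC(=S)Oc4ccccc4)[C@H]1O[C@H]12
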